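**Retrosynthetic overview** (flavanone numbering for rings A and C; C1' is the methine on C8; ring B is the ring on C1')

1. The strategy rests on the six-membered carbocycle on C1': an enolised β-diketone (C2''–OH, C6''=O) on either side of the C1'-bearing carbon C1'', two quaternary C(CH3)2 carbons (C3'', C5'') and the lone ketone C4'' between them. This is a phloroglucinol ring after four C-methylations, so its four C–CH3 bonds are cut back to a free 2,4,6-trihydroxyphenyl ring B.
2. Ring C is cut at C2–Ph (asymmetric rhodium 1,4-addition of phenylboronic acid to a chromone) and at O1–C2 (acid closure of a C4a alkynyl acetal onto the C8a oxygen). This three-carbon handle is placed on ring A before the methylation and rides through it as a spectator, because C-acylation of ring A afterwards would have to compete with the acidic triketone enol.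
3. The C1'–ring B bond comes from a chiral-phosphoric-acid Friedel–Crafts addition of 1,3,5-tris(allyloxy)benzene to the o-quinone methide of a ring A o-hydroxybenzyl alcohol, which sets C1'. Ring A derives from 3,5-dihydroxy-4-methylbenzoic acid through the symmetric phenol 5, whose free OH becomes O1.
4. Ring order: ring A (aromatic from the start), ring B attached as an arene, ring B dearomatised to the triketone (step 13, no ring closure), ring C closed (step 14), C2 set (step 16), benzyl groups removed.

Key step: step 13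

Remark: C1' keeps one spatial arrangement from 12 to 27; its CIP letter reads S in 21–27 and R in 12–18 only because the priority order of its two ring substituents changes.

**Step 1**
Reactants: 1 3,5-dihydroxy-4-methylbenzoic acid
Product: 2 benzyl 3,5-bis(benzyloxy)-4-methylbenzoate
Conditions: BnBr (3.5 equiv), K2CO3 (4 equiv), DMF, 60 °C
Reagents that add atoms: benzyl bromide, BrCc1ccccc1
Why: Williamson O-alkylation of both phenols together with carboxylate alkylation (SN2 on benzyl bromide) should give the fully benzylated ester in one operation.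

**Step 2**
Reactants: 2 benzyl 3,5-bis(benzyloxy)-4-methylbenzoate
Product: 3 2-[3,5-bis(benzyloxy)-4-methylphenyl]propan-2-ol
Conditions: MeMgBr (3.5 equiv), THF, 0 °C to rt; aq NH4Cl
Reagents that add atoms: methylmagnesium bromide, C[Mg]Br
Why: Double Grignard addition to the ester gives the tertiary benzylic carbinol needed for the aryl-to-oxygen shift of the next step.

**Step 3**
Reactants: 3 2-[3,5-bis(benzyloxy)-4-methylphenyl]propan-2-ol
Product: 5 3,5-bis(benzyloxy)-4-methylphenol, via tertiary hydroperoxide 4 (not isolated)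
Conditions: 50% aq H2O2, cat. H2SO4, THF, 0 °C; crude 4 then BF3·OEt2, CH2Cl2, 0 °C
Reagents that add atoms: hydrogen peroxide, OO
Why: Hock-type benzylic hydroperoxide rearrangement, in which acid exchanges the tertiary OH for OOH and the Lewis acid triggers aryl migration to oxygen, the resulting hemiketal collapsing to the phenol and acetone; the benzyl ethers should tolerate the short, cold acid exposure.

**Step 4**
Reactants: 5 3,5-bis(benzyloxy)-4-methylphenol
Product: 6 4,6-bis(benzyloxy)-2-hydroxy-5-methylbenzaldehyde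
Conditions: MgCl2 (2 equiv), Et3N (4 equiv), (CH2O)n (6 equiv), MeCN, reflux
Reagents that add atoms: paraformaldehyde (as formaldehyde), C=O
Why: Magnesium-mediated ortho-formylation (Casiraghi–Skattebøl), in which the magnesium phenoxide delivers formaldehyde to an ortho carbon and a second formaldehyde oxidises the hydroxymethyl group by hydride transfer; the two ortho positions are equivalent and the chelated product resists a second formylation.

**Step 5**
Reactants: 6 4,6-bis(benzyloxy)-2-hydroxy-5-methylbenzaldehyde; 7 isobutylmagnesium bromide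
Product: 8 rac-3,5-bis(benzyloxy)-2-(1-hydroxy-3-methylbutyl)-4-methylphenol
Conditions: 7 (3 equiv), THF, −40 °C to 0 °C; aq NH4Cl
Reagents that add atoms: isobutylmagnesium bromide (7), CC(C)C[Mg]Br
Why: Grignard 1,2-addition to the aldehyde after deprotonation of the phenol by the first equivalent gives the o-hydroxybenzyl alcohol as a racemate, which is acceptable because the carbinol carbon becomes planar in step 7.

**Step 6**
Reactants: 9 phloroglucinol
Product: 10 1,3,5-tris(allyloxy)benzene
Conditions: allyl bromide (4 equiv), K2CO3, DMF, 50 °C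
Reagents that add atoms: allyl bromide, C=CCBr
Why: Threefold Williamson O-allylation; allyl is chosen because zerovalent palladium later removes it without touching benzyl or MOM ethers.

**Step 7**
Reactants: 8 rac-3,5-bis(benzyloxy)-2-(1-hydroxy-3-methylbutyl)-4-methylphenol; 10 1,3,5-tris(allyloxy)benzene
Product: 12 3,5-bis(benzyloxy)-4-methyl-2-[(1R)-3-methyl-1-[2,4,6-tris(allyloxy)phenyl]butyl]phenol, via o-quinone methide 11 (not isolated)
Conditions: TRIP [3,3'-bis(2,4,6-triisopropylphenyl)-BINOL hydrogen phosphate] (10 mol%), 10 (2.5 equiv), 5 Å MS, toluene, −20 °C to rt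
Reagents that add atoms: none
Why: Chiral-phosphoric-acid Friedel–Crafts alkylation through an o-quinone methide, in which the acid dehydrates 8 to 11, 11 stays hydrogen-bonded to the chiral phosphate through its carbonyl oxygen, and the symmetric arene 10 adds to the exocyclic carbon from the face left open by the 3,3'-aryl groups, which sets C1'; the catalyst antipode that gives the configuration drawn is fixed in a first run with both antipodes.

**Step 8**
Reactants: 12 3,5-bis(benzyloxy)-4-methyl-2-[(1R)-3-methyl-1-[2,4,6-tris(allyloxy)phenyl]butyl]phenol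
Product: 13 4,6-bis(benzyloxy)-2-hydroxy-5-methyl-3-[(1R)-3-methyl-1-[2,4,6-tris(allyloxy)phenyl]butyl]benzaldehyde
Conditions: MgCl2 (3 equiv), Et3N (6 equiv), (CH2O)n (8 equiv), MeCN/THF, reflux
Reagents that add atoms: paraformaldehyde (as formaldehyde), C=O
Why: Second magnesium-mediated ortho-formylation, directed by the only phenol in the molecule to its one free ortho carbon (C4a), so the two unsubstituted carbons of the trialkoxy ring B should stay untouched.

**Step 9**
Reactants: 13 4,6-bis(benzyloxy)-2-hydroxy-5-methyl-3-[(1R)-3-methyl-1-[2,4,6-tris(allyloxy)phenyl]butyl]benzaldehyde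
Product: 14 4,6-bis(benzyloxy)-2-(methoxymethoxy)-5-methyl-3-[(1R)-3-methyl-1-[2,4,6-tris(allyloxy)phenyl]butyl]benzaldehyde
Conditions: NaH (1.3 equiv), MOMCl (1.5 equiv), THF/DMF, 0 °C
Reagents that add atoms: chloromethyl methyl ether, COCCl
Why: O-alkylation of the sodium phenoxide masks the C8a oxygen as an acetal that survives carbonate, Grignard reagent, palladium and methoxide and leaves under the acid of step 14.

**Step 10**
Reactants: 14 4,6-bis(benzyloxy)-2-(methoxymethoxy)-5-methyl-3-[(1R)-3-methyl-1-[2,4,6-tris(allyloxy)phenyl]butyl]benzaldehyde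
Product: 15 1,5-bis(benzyloxy)-2-ethynyl-3-(methoxymethoxy)-6-methyl-4-[(1R)-3-methyl-1-[2,4,6-tris(allyloxy)phenyl]butyl]benzene
Conditions: dimethyl (1-diazo-2-oxopropyl)phosphonate (1.5 equiv), K2CO3 (2 equiv), MeOH/THF, rt
Reagents that add atoms: dimethyl (1-diazo-2-oxopropyl)phosphonate, COP(=O)(OC)C(=[N+]=[N-])C(C)=O
Why: Ohira–Bestmann (Seyferth–Gilbert) homologation converts the non-enolisable aldehyde into the terminal alkyne under mild carbonate/methanol conditions that spare allyl, benzyl and MOM ethers.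

**Step 11**
Reactants: 15 1,5-bis(benzyloxy)-2-ethynyl-3-(methoxymethoxy)-6-methyl-4-[(1R)-3-methyl-1-[2,4,6-tris(allyloxy)phenyl]butyl]benzene
Product: 17 1,5-bis(benzyloxy)-2-(3,3-diethoxyprop-1-yn-1-yl)-3-(methoxymethoxy)-6-methyl-4-[(1R)-3-methyl-1-[2,4,6-tris(allyloxy)phenyl]butyl]benzene, via alkynylmagnesium bromide 16 (not isolated)
Conditions: EtMgBr (1.2 equiv), THF, 40 °C; then HC(OEt)3 (4 equiv), toluene, 85 °C; aq NaHCO3
Reagents that add atoms: triethyl orthoformate, CCOC(OCC)OCC
Why: Deprotonation of the alkyne and substitution of one ethoxy group of the orthoformate by the alkynyl Grignard reagent (Bodroux–Chichibabin-type acetal synthesis) installs the alkynyl acetal, a base-inert and non-enolisable mask for C4, C3 and C2 of ring C.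

**Step 12**
Reactants: 17 1,5-bis(benzyloxy)-2-(3,3-diethoxyprop-1-yn-1-yl)-3-(methoxymethoxy)-6-methyl-4-[(1R)-3-methyl-1-[2,4,6-tris(allyloxy)phenyl]butyl]benzene
Product: 18 2-[(1R)-1-[2,4-bis(benzyloxy)-5-(3,3-diethoxyprop-1-yn-1-yl)-6-(methoxymethoxy)-3-methylphenyl]-3-methylbutyl]benzene-1,3,5-triol
Conditions: Pd(PPh3)4 (5 mol%), morpholine (10 equiv), THF, rt, argon; used promptly
Reagents that add atoms: none
Why: Tsuji–Trost deallylation, in which zerovalent palladium ionises each aryl allyl ether to a π-allyl complex that morpholine captures, frees the three ring B hydroxyls while benzyl ethers, MOM ether, acetal and the internal alkyne should stay intact.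

**Step 13**
Reactants: 18 2-[(1R)-1-[2,4-bis(benzyloxy)-5-(3,3-diethoxyprop-1-yn-1-yl)-6-(methoxymethoxy)-3-methylphenyl]-3-methylbutyl]benzene-1,3,5-triol; 19 iodomethane
Product: 21 2-[(1S)-1-[2,4-bis(benzyloxy)-5-(3,3-diethoxyprop-1-yn-1-yl)-6-(methoxymethoxy)-3-methylphenyl]-3-methylbutyl]-3-hydroxy-4,4,6,6-tetramethylcyclohex-2-ene-1,5-dione, via gem-dimethyl dienone 20 (not isolated)
Conditions: NaOMe (6 equiv), 19 (8 equiv), MeOH, 0 °C to 45 °C, argon; then cold NaH2PO4 buffer (pH 5)
Reagents that add atoms: iodomethane (19), CI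
Why: Methoxide ionises the free phloroglucinol ring B, whose phenolate reacts through its ring carbons: each of the two unsubstituted carbons is methylated, the dienone formed (as in 20) re-enolises and the same carbon is methylated again, so that four C–CH3 bonds form and the arene ends as the tetramethyl triketone, enolised at the carbon that bears C1' (sodium enolate until work-up). The closest known reaction is the iodomethane/sodium methoxide C-tetramethylation of phloroglucinol derivatives used to prepare syncarpic acid and its 6-substituted congeners. No ring is closed and no stereocentre is created; C1' is only carried through, and because ring A has no free hydroxyl it cannot form a quinone methide, so there is no fragmentation–recombination route to scramble C1'. The step needs C- over O-methylation and a stop after four methyl groups: the protic medium and the soft electrophile favour carbon, and the carbon attached to C1' is shielded by its branched substituent and ends inside a stabilised, weakly nucleophilic triketone enolate. The alkyne, acetal, MOM and benzyl groups of ring A are inert to methoxide and iodomethane.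

**Step 14**
Reactants: 21 2-[(1S)-1-[2,4-bis(benzyloxy)-5-(3,3-diethoxyprop-1-yn-1-yl)-6-(methoxymethoxy)-3-methylphenyl]-3-methylbutyl]-3-hydroxy-4,4,6,6-tetramethylcyclohex-2-ene-1,5-dione
Product: 23 5,7-bis(benzyloxy)-8-[(1S)-1-(2-hydroxy-3,3,5,5-tetramethyl-4,6-dioxocyclohex-1-en-1-yl)-3-methylbutyl]-6-methyl-4H-chromen-4-one, via ketoaldehyde phenol 22 (not isolated)
Conditions: 2 M aq H2SO4, THF/MeOH, 45 °C
Reagents that add atoms: water, O
Why: One acid treatment hydrolyses the acetal to the ynal, adds water to the alkyne carbon next to the ring (conjugate hydration, assisted by three ortho/para alkoxy groups), removes the MOM group and lets the freed C8a phenol of 22 condense with the aldehyde (6-exo-trig hemiacetal, then dehydration) to the pyranone of ring C; no base is present, so the phenol that is briefly free ortho to C1' should not open a retro-Michael path.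

**Step 15**
Reactants: 23 5,7-bis(benzyloxy)-8-[(1S)-1-(2-hydroxy-3,3,5,5-tetramethyl-4,6-dioxocyclohex-1-en-1-yl)-3-methylbutyl]-6-methyl-4H-chromen-4-one
Product: 24 5,7-bis(benzyloxy)-8-[(1S)-1-[2-(benzyloxy)-3,3,5,5-tetramethyl-4,6-dioxocyclohex-1-en-1-yl]-3-methylbutyl]-6-methyl-4H-chromen-4-one
Conditions: BnBr (1.3 equiv), Cs2CO3 (1.5 equiv), DMF, rt
Reagents that add atoms: benzyl bromide, BrCc1ccccc1
Why: O-alkylation of the caesium enolate of the hindered 2-substituted β-diketone (C-alkylation is blocked by the branched C1' substituent, and both enol oxygens give the same ether) hides the acidic, metal-chelating enol as a benzyl vinylogous ester that the final hydrogenolysis removes.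

**Step 16**
Reactants: 24 5,7-bis(benzyloxy)-8-[(1S)-1-[2-(benzyloxy)-3,3,5,5-tetramethyl-4,6-dioxocyclohex-1-en-1-yl]-3-methylbutyl]-6-methyl-4H-chromen-4-one; 25 phenylboronic acid
Product: 26 (2R)-5,7-bis(benzyloxy)-8-[(1S)-1-[2-(benzyloxy)-3,3,5,5-tetramethyl-4,6-dioxocyclohex-1-en-1-yl]-3-methylbutyl]-6-methyl-2-phenyl-2,3-dihydro-4H-chromen-4-one
Conditions: [Rh(OH)(cod)]2 (3 mol%), (R)-MeO-F12-BIPHEP [(R)-6,6'-dimethoxy-2,2'-bis[bis(3,4,5-trifluorophenyl)phosphino]biphenyl] (7 mol%), 25 (3 equiv), toluene/H2O 10:1, 40 °C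
Reagents that add atoms: phenylboronic acid (25), OB(O)c1ccccc1
Why: Hayashi–Miyaura rhodium-catalysed asymmetric 1,4-addition of the arylboronic acid to the chromone C2=C3 bond, in which the chiral bisphosphine controls the face of phenyl transfer and so sets C2 (catalyst control, C1' being remote); the (R)-ligand is expected by analogy with cyclic enones to give 2R, and this is checked on 5,7-bis(benzyloxy)chromone before use.

**Step 17**
Reactants: 26 (2R)-5,7-bis(benzyloxy)-8-[(1S)-1-[2-(benzyloxy)-3,3,5,5-tetramethyl-4,6-dioxocyclohex-1-en-1-yl]-3-methylbutyl]-6-methyl-2-phenyl-2,3-dihydro-4H-chromen-4-one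
Product: 27 (2R)-5,7-dihydroxy-8-[(1S)-1-(2-hydroxy-3,3,5,5-tetramethyl-4,6-dioxocyclohex-1-en-1-yl)-3-methylbutyl]-6-methyl-2-phenylchroman-4-one (CNP0249552.1)
Conditions: H2 (1 atm), 10% Pd/C, EtOAc/MeOH, rt
Reagents that add atoms: none
Why: Heterogeneous hydrogenolysis cleaves the two aryl benzyl ethers and the benzyl enol ether at room temperature without acid or base, so neither C2 (retro-oxa-Michael) nor C1' (retro-Michael) should be put at risk.

**Compound list**

1 | 3,5-dihydroxy-4-methylbenzoic acid | Cc1c(O)cc(C(=O)O)cc1O | starting material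
2 | benzyl 3,5-bis(benzyloxy)-4-methylbenzoate | Cc1c(OCc2ccccc2)cc(C(=O)OCc2ccccc2)cc1OCc1ccccc1 | intermediate
3 | 2-[3,5-bis(benzyloxy)-4-methylphenyl]propan-2-ol | Cc1c(OCc2ccccc2)cc(C(C)(C)O)cc1OCc1ccccc1 | intermediate
4 | 2-[3,5-bis(benzyloxy)-4-methylphenyl]propan-2-yl hydroperoxide | Cc1c(OCc2ccccc2)cc(C(C)(C)OO)cc1OCc1ccccc1 | intermediate (not isolated)
5 | 3,5-bis(benzyloxy)-4-methylphenol | Cc1c(OCc2ccccc2)cc(O)cc1OCc1ccccc1 | intermediate
6 | 4,6-bis(benzyloxy)-2-hydroxy-5-methylbenzaldehyde | Cc1c(OCc2ccccc2)cc(O)c(C=O)c1OCc1ccccc1 | intermediate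
7 | isobutylmagnesium bromide | CC(C)C[Mg]Br | starting material
8 | rac-3,5-bis(benzyloxy)-2-(1-hydroxy-3-methylbutyl)-4-methylphenol | Cc1c(OCc2ccccc2)cc(O)c(C(O)CC(C)C)c1OCc1ccccc1 | intermediate
9 | phloroglucinol | Oc1cc(O)cc(O)c1 | starting material
10 | 1,3,5-tris(allyloxy)benzene | C=CCOc1cc(OCC=C)cc(OCC=C)c1 | intermediate
11 | o-quinone methide: 3,5-bis(benzyloxy)-4-methyl-6-(3-methylbutylidene)cyclohexa-2,4-dien-1-one | CC1=C(OCc2ccccc2)C(=CCC(C)C)C(=O)C=C1OCc1ccccc1 | intermediate (not isolated)
12 | 3,5-bis(benzyloxy)-4-methyl-2-[(1R)-3-methyl-1-[2,4,6-tris(allyloxy)phenyl]butyl]phenol | Cc1c(OCc2ccccc2)cc(O)c([C@H](CC(C)C)c2c(OCC=C)cc(OCC=C)cc2OCC=C)c1OCc1ccccc1 | intermediate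
13 | 4,6-bis(benzyloxy)-2-hydroxy-5-methyl-3-[(1R)-3-methyl-1-[2,4,6-tris(allyloxy)phenyl]butyl]benzaldehyde | Cc1c(OCc2ccccc2)c(C=O)c(O)c([C@H](CC(C)C)c2c(OCC=C)cc(OCC=C)cc2OCC=C)c1OCc1ccccc1 | intermediate
14 | 4,6-bis(benzyloxy)-2-(methoxymethoxy)-5-methyl-3-[(1R)-3-methyl-1-[2,4,6-tris(allyloxy)phenyl]butyl]benzaldehyde | Cc1c(OCc2ccccc2)c(C=O)c(OCOC)c([C@H](CC(C)C)c2c(OCC=C)cc(OCC=C)cc2OCC=C)c1OCc1ccccc1 | intermediate
15 | 1,5-bis(benzyloxy)-2-ethynyl-3-(methoxymethoxy)-6-methyl-4-[(1R)-3-methyl-1-[2,4,6-tris(allyloxy)phenyl]butyl]benzene | Cc1c(OCc2ccccc2)c(C#C)c(OCOC)c([C@H](CC(C)C)c2c(OCC=C)cc(OCC=C)cc2OCC=C)c1OCc1ccccc1 | intermediate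
16 | bromomagnesium acetylide of 15 | Cc1c(OCc2ccccc2)c(C#C[Mg]Br)c(OCOC)c([C@H](CC(C)C)c2c(OCC=C)cc(OCC=C)cc2OCC=C)c1OCc1ccccc1 | intermediate (not isolated)
17 | 1,5-bis(benzyloxy)-2-(3,3-diethoxyprop-1-yn-1-yl)-3-(methoxymethoxy)-6-methyl-4-[(1R)-3-methyl-1-[2,4,6-tris(allyloxy)phenyl]butyl]benzene | Cc1c(OCc2ccccc2)c(C#CC(OCC)OCC)c(OCOC)c([C@H](CC(C)C)c2c(OCC=C)cc(OCC=C)cc2OCC=C)c1OCc1ccccc1 | intermediate
18 | 2-[(1R)-1-[2,4-bis(benzyloxy)-5-(3,3-diethoxyprop-1-yn-1-yl)-6-(methoxymethoxy)-3-methylphenyl]-3-methylbutyl]benzene-1,3,5-triol (key-step precursor) | Cc1c(OCc2ccccc2)c(C#CC(OCC)OCC)c(OCOC)c([C@H](CC(C)C)c2c(O)cc(O)cc2O)c1OCc1ccccc1 | intermediate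
19 | iodomethane | CI | starting material
20 | half-methylated stage: ring B as a 4-substituted 3,5-dihydroxy-6,6-dimethylcyclohexa-2,4-dien-1-one, C1' as in 18 | Cc1c(OCc2ccccc2)c(C#CC(OCC)OCC)c(OCOC)c([C@H](CC(C)C)C2=C(O)C(C)(C)C(=O)C=C2O)c1OCc1ccccc1 | intermediate (not isolated)
21 | 2-[(1S)-1-[2,4-bis(benzyloxy)-5-(3,3-diethoxyprop-1-yn-1-yl)-6-(methoxymethoxy)-3-methylphenyl]-3-methylbutyl]-3-hydroxy-4,4,6,6-tetramethylcyclohex-2-ene-1,5-dione (key-step product) | Cc1c(OCc2ccccc2)c(C#CC(OCC)OCC)c(OCOC)c([C@H](CC(C)C)C2=C(O)C(C)(C)C(=O)C(C)(C)C2=O)c1OCc1ccccc1 | intermediate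
22 | 3-[2,4-bis(benzyloxy)-6-hydroxy-5-[(1S)-1-(2-hydroxy-3,3,5,5-tetramethyl-4,6-dioxocyclohex-1-en-1-yl)-3-methylbutyl]-3-methylphenyl]-3-oxopropanal | Cc1c(OCc2ccccc2)c(C(=O)CC=O)c(O)c([C@H](CC(C)C)C2=C(O)C(C)(C)C(=O)C(C)(C)C2=O)c1OCc1ccccc1 | intermediate (not isolated)
23 | 5,7-bis(benzyloxy)-8-[(1S)-1-(2-hydroxy-3,3,5,5-tetramethyl-4,6-dioxocyclohex-1-en-1-yl)-3-methylbutyl]-6-methyl-4H-chromen-4-one | O=c1ccoc2c([C@H](CC(C)C)C3=C(O)C(C)(C)C(=O)C(C)(C)C3=O)c(OCc3ccccc3)c(C)c(OCc3ccccc3)c12 | intermediate
24 | 5,7-bis(benzyloxy)-8-[(1S)-1-[2-(benzyloxy)-3,3,5,5-tetramethyl-4,6-dioxocyclohex-1-en-1-yl]-3-methylbutyl]-6-methyl-4H-chromen-4-one | O=c1ccoc2c([C@H](CC(C)C)C3=C(OCc4ccccc4)C(C)(C)C(=O)C(C)(C)C3=O)c(OCc3ccccc3)c(C)c(OCc3ccccc3)c12 | intermediate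
25 | phenylboronic acid | OB(O)c1ccccc1 | starting material
26 | (2R)-5,7-bis(benzyloxy)-8-[(1S)-1-[2-(benzyloxy)-3,3,5,5-tetramethyl-4,6-dioxocyclohex-1-en-1-yl]-3-methylbutyl]-6-methyl-2-phenyl-2,3-dihydro-4H-chromen-4-one | O=C1C[C@H](c2ccccc2)Oc2c([C@H](CC(C)C)C3=C(OCc4ccccc4)C(C)(C)C(=O)C(C)(C)C3=O)c(OCc3ccccc3)c(C)c(OCc3ccccc3)c21 | intermediate
27 | (2R)-5,7-dihydroxy-8-[(1S)-1-(2-hydroxy-3,3,5,5-tetramethyl-4,6-dioxocyclohex-1-en-1-yl)-3-methylbutyl]-6-methyl-2-phenylchroman-4-one | Cc1c(O)c2c(c([C@H](CC(C)C)C3=C(O)C(C)(C)C(=O)C(C)(C)C3=O)c1O)O[C@@H](c1ccccc1)CC2=O | target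

**Step count**

Total: 17 steps. Longest linear sequence: 16 steps (steps 1–5 and 7–17, from 1); step 6 is a one-step side branch.

**Steps most likely to fail**

Step 13 (key step). O-methylation may compete with C-methylation, the sequence may stall before the fourth methyl group or run on to a fifth methylation at the carbon carrying C1', and the free triol may oxidise in air. The fallback brings the tetramethyl ring in ready-made instead of building it on the substrate, and sets out from 8. The o-quinone methide 11 is generated from 8 with TRIP of the appropriate handedness and intercepted by syncarpic acid F1, made separately from phloroglucinol 9 by the established acetylation, exhaustive methylation and deacetylation. Asymmetric conjugate addition of cyclic 1,3-diones to such quinone methides under chiral phosphoric acids is known, and it should give the phenol–triketone adduct F2. Phenol and enol are both capped with chloromethyl methyl ether/NaH to give the bis-MOM compound F3. N-Iodosuccinimide then iodinates the single free ring A carbon (C4a) to give the aryl iodide F4, and Sonogashira coupling with 3,3-diethoxyprop-1-yne (Pd(PPh3)2Cl2, CuI, Et3N) gives the alkynyl acetal F5. The acid treatment of step 14 removes both MOM groups and closes ring C, which brings the route back at chromone 23.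

Step 7. Facial discrimination may be weak because the trialkoxyarene offers no hydrogen-bond donor to the phosphate, and the alkyl quinone methide may tautomerise to the vinylphenol and oligomerise. The fallback replaces asymmetric catalysis by resolution and sets out from 8 and 10. Diphenyl phosphate catalysis gives the racemic diarylmethine F6. Its phenol is carbamoylated with (S)-1-phenylethyl isocyanate and the two diastereomeric carbamates are separated by chromatography or crystallisation. The one with the required C1' configuration, the carbamate F7, is cleaved with K2CO3/MeOH, which returns the route to 12.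

Step 16. Addition to the electron-rich, peri-substituted chromone may be slow, with protodeboronation competing, and facial control next to the bulky C8 substituent may be incomplete. The fallback replaces catalyst control by unselective addition, separation and recycling, and sets out from 24. Addition of 25 with [Rh(OH)(cod)]2 and an achiral bisphosphine gives 26 together with its C2 epimer, the (2S)-flavanone F8, and the two diastereomers are separated by chromatography. F8 is re-equilibrated at C2 with DBU through the ring-opened 2'-hydroxychalcone (retro-oxa-Michael then oxa-Michael) and separated again, converging on 26. C1' should be untouched because the triketone is capped as its benzyl enol ether.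

**Further compounds**

F1 | step 13 | syncarpic acid (enol of 2,2,4,4-tetramethylcyclohexane-1,3,5-trione) | CC1(C)C(=O)C=C(O)C(C)(C)C1=O
F2 | step 13 | 2-[(1S)-1-[2,4-bis(benzyloxy)-6-hydroxy-3-methylphenyl]-3-methylbutyl]-3-hydroxy-4,4,6,6-tetramethylcyclohex-2-ene-1,5-dione | Cc1c(OCc2ccccc2)cc(O)c([C@H](CC(C)C)C2=C(O)C(C)(C)C(=O)C(C)(C)C2=O)c1OCc1ccccc1
F3 | step 13 | bis-MOM ether of F2 (aryl OMOM and enol OMOM) | Cc1c(OCc2ccccc2)cc(OCOC)c([C@H](CC(C)C)C2=C(OCOC)C(C)(C)C(=O)C(C)(C)C2=O)c1OCc1ccccc1
F4 | step 13 | C4a iodide of F3 | Cc1c(OCc2ccccc2)c(I)c(OCOC)c([C@H](CC(C)C)C2=C(OCOC)C(C)(C)C(=O)C(C)(C)C2=O)c1OCc1ccccc1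
F5 | step 13 | C4a 3,3-diethoxyprop-1-yn-1-yl derivative of F3 (enol MOM ether of 21) | Cc1c(OCc2ccccc2)c(C#CC(OCC)OCC)c(OCOC)c([C@H](CC(C)C)C2=C(OCOC)C(C)(C)C(=O)C(C)(C)C2=O)c1OCc1ccccc1
F6 | step 7 | racemic 12 | Cc1c(OCc2ccccc2)cc(O)c(C(CC(C)C)c2c(OCC=C)cc(OCC=C)cc2OCC=C)c1OCc1ccccc1
F7 | step 7 | N-[(1S)-1-phenylethyl]carbamate of 12 (aryl carbamate at the phenol oxygen) | Cc1c(OCc2ccccc2)cc(OC(=O)N[C@@H](C)c2ccccc2)c([C@H](CC(C)C)c2c(OCC=C)cc(OCC=C)cc2OCC=C)c1OCc1ccccc1
F8 | step 16 | (2S) epimer of 26 | O=C1C[C@@H](c2ccccc2)Oc2c([C@H](CC(C)C)C3=C(OCc4ccccc4)C(C)(C)C(=O)C(C)(C)C3=O)c(OCc3ccccc3)c(C)c(OCc3ccccc3)c21
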